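## Retrosynthetic overview

1. The target is opened from an (E)-α-alkylidene, cis-fused γ-lactone that also carries a masked enal (tertiary carbinol bearing a 2-ethoxy-1-methylvinyl group). One i-Bu2AlH reduction plus mild acid releases the 1,4-diol, the 3-hydroxypropyl group and the tetrasubstituted enal together.
2. The alkylidene comes from a lactone aldol condensation with dienal 29; the masked enal comes from adding 2-lithio-1-ethoxypropene to the C7 ketone.
3. Key step: an acyl radical closes 5-exo onto the β-carbon of a cyclohexenone (C1–C5 bond, spiro quaternary centre), and the α-keto radical is intercepted by an allyl sulfone (C6–allyl). A hydroxyl-directed reduction and lactonisation follow.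
4. The cyclisation substrate comes from cyclohexane-1,3-dione by Stork–Danheiser chemistry (Davis hydroxylation sets C10), alkene cleavage and an enamine/photoredox α-alkylation (sets C2).
5. Ring order: six-membered carbocycle first (from the dione), cyclopentane second (radical spirocyclisation), temporary lactone third (opened in the last step).

Locants: spiro[4.5]decane numbering of the target is used for all spiro compounds (C1 secondary carbinol, C2 side-chain carbon, C5 spiro carbon, C6 hydroxypropyl carbon, C7 alkylidene carbon, C10 tertiary carbinol).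

Assumption: the sense of induction of the oxaziridine (step 3) and of the imidazolidinone (step 6) is taken by analogy with 2-methyl-1-tetralone and with the bromomalonate alkylation of simple aldehydes; if the opposite sense is found, the enantiomeric reagent or catalyst is used.

## Route

Step 1
Reactants: 1 cyclohexane-1,3-dione
Product: 2 3-methoxycyclohex-2-en-1-one
Conditions: MeOH, TsOH·H2O (5 mol%), 3 Å molecular sieves, reflux
Reagents that add atoms: methanol, CO
Why: Acid-catalysed O-alkylation of the enol of a 1,3-diketone (vinylogous esterification) gives the vinylogous ester and creates no stereocentre.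

Step 2
Reactants: 2 3-methoxycyclohex-2-en-1-one
Product: 3 3-methoxy-6-methylcyclohex-2-en-1-one (racemic)
Conditions: LiN(i-Pr)2, THF, −78 °C; MeI, −78 → 0 °C
Reagents that add atoms: iodomethane, CI
Why: Kinetic deprotonation of a vinylogous ester occurs at the α′ carbon and the enolate is C-methylated (Stork–Danheiser enolate alkylation); the racemic centre is planarised again in step 3.

Step 3
Reactants: 3 3-methoxy-6-methylcyclohex-2-en-1-one
Product: 4 (6S)-6-hydroxy-3-methoxy-6-methylcyclohex-2-en-1-one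
Conditions: KN(SiMe3)2, THF, −78 °C; (−)-[(8,8-dichlorocamphoryl)sulfonyl]oxaziridine, −78 → −40 °C; AcOH
Reagents that add atoms: (−)-[(8,8-dichlorocamphoryl)sulfonyl]oxaziridine, CC1(C)C2CCC13CS(=O)(=O)N4OC34C2(Cl)Cl
Why: Davis asymmetric enolate hydroxylation, in which the chiral N-sulfonyloxaziridine transfers oxygen to one face of the planar tetrasubstituted potassium enolate (reagent control) and sets the (S)-tertiary carbinol that becomes C10.

Step 4
Reactants: 4 (6S)-6-hydroxy-3-methoxy-6-methylcyclohex-2-en-1-one; 5 5-bromopent-1-ene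
Product: 8 (4S)-4-hydroxy-4-methyl-3-(pent-4-en-1-yl)cyclohex-2-en-1-one, via Grignard reagent 6 (not isolated), via diol adduct 7 (not isolated)
Conditions: 5, Mg, THF, rt; then 4 (Grignard 3.2 equiv), THF, −78 → 0 °C; then 1 M HCl, THF, rt
Reagents that add atoms: water, O
Why: Stork–Danheiser transposition, i.e. 1,2-addition to the vinylogous ester carbonyl then acid hydrolysis of the enol ether and loss of water, gives the 3-substituted enone while the carbinol centre, which has no acidic hydrogen, is untouched.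

Step 5
Reactants: 8 (4S)-4-hydroxy-4-methyl-3-(pent-4-en-1-yl)cyclohex-2-en-1-one
Product: 10 4-[(6S)-6-hydroxy-6-methyl-3-oxocyclohex-1-en-1-yl]butanal, via diol 9 (not isolated)
Conditions: OsO4 (2 mol%), NaIO4 (4 equiv), 2,6-lutidine, 1,4-dioxane/H2O 3:1, rt
Reagents that add atoms: sodium periodate (oxygen relayed through OsO4), [Na+].[O-]I(=O)(=O)=O
Why: Lemieux–Johnson cleavage, in which the electron-rich monosubstituted alkene is dihydroxylated far faster than the electron-poor trisubstituted enone alkene and the diol is cut to the aldehyde.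

Step 6
Reactants: 10 4-[(6S)-6-hydroxy-6-methyl-3-oxocyclohex-1-en-1-yl]butanal
Product: 11 methyl (3S)-3-formyl-5-[(6S)-6-hydroxy-6-methyl-3-oxocyclohex-1-en-1-yl]pentanoate
Conditions: BrCH2CO2Me (2 equiv), (2S,5R)-2-tert-butyl-3,5-dimethylimidazolidin-4-one·TfOH (20 mol%), fac-Ir(ppy)3 (0.5 mol%), 2,6-lutidine, DMF, blue LEDs, 0 °C → rt
Reagents that add atoms: methyl bromoacetate, COC(=O)CBr
Why: MacMillan photoredox/enamine α-alkylation, in which the electrophilic •CH2CO2Me radical (from photoreduction of the bromide) adds to the unshielded face of the chiral (E)-enamine and sets the future C2 centre under catalyst control, while the electron-poor enone does not accept this radical.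

Step 7 (key step)
Reactants: 11 methyl (3S)-3-formyl-5-[(6S)-6-hydroxy-6-methyl-3-oxocyclohex-1-en-1-yl]pentanoate
Product: 12 methyl 2-[(2S,5R,6S,10S)-10-hydroxy-10-methyl-1,7-dioxo-6-(prop-2-en-1-yl)spiro[4.5]decan-2-yl]acetate
Conditions: (n-Bu4N)4[W10O32] (4 mol%), allyl phenyl sulfone (5 equiv), NaHCO3 (1.5 equiv), MeCN (0.03 M), 390 nm LEDs, 20 °C, degassed
Reagents that add atoms: allyl phenyl sulfone, C=CCS(=O)(=O)c1ccccc1
Why: Proposed new method: photoexcited decatungstate abstracts the formyl hydrogen of 11 (the weakest and most hydridic C–H present) and the nucleophilic acyl radical closes 5-exo onto the enone β-carbon (a radical Stetter-type Giese cyclisation; closest known reactions are decatungstate hydroacylation of enones, decatungstate C–H allylation with allyl sulfones and acyl-selenide cyclisation/Keck allylation cascades), forming the C1–C5 bond and the spiro quaternary centre on the face syn to the small C10 hydroxyl and anti to the pseudo-axial C10 methyl with the C2 ester arm on the side of the planar enone carbon and away from the fully substituted C10, after which the electrophilic α-keto radical at C6 adds to allyl phenyl sulfone and expels PhSO2• (reduced to sulfinate by the reduced polyoxotungstate, which closes the cycle), the allyl group entering axially on the face of the flat C1 carbonyl and anti to the pseudo-axial C4 methylene.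

Step 8
Reactants: 12 methyl 2-[(2S,5R,6S,10S)-10-hydroxy-10-methyl-1,7-dioxo-6-(prop-2-en-1-yl)spiro[4.5]decan-2-yl]acetate
Product: 14 cis-fused γ-lactone (1R,2S,5S,6S,10S)-6-allyl-10-hydroxy-10-methyl-7-oxospiro[4.5]decane with C1–O acylated by the C2 CH2C(=O) arm, via hydroxy ester 13 (not isolated)
Conditions: Me4NBH(OAc)3 (5 equiv), MeCN/AcOH 1:1, −30 → 0 °C; then rt, 8 h
Reagents that add atoms: none
Why: Evans–Saksena hydroxyl-directed reduction, in which the C10–O-bound acetoxyborohydride delivers hydride intramolecularly to the C1 ketone from the C10 side (also the face anti to the C2 arm) so that the new hydroxyl is cis to the ester arm and lactonises, while the C7 ketone, which has no β-hydroxyl, is not reduced.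

Step 9
Reactants: 14 cis-fused γ-lactone with 6-allyl and 7-oxo groups
Product: 16 cis-fused γ-lactone (1R,2S,5S,6S,10S)-10-hydroxy-6-(3-hydroxypropyl)-10-methyl-7-oxospiro[4.5]decane with C1–O acylated by the C2 CH2C(=O) arm, via boronate 15 (not isolated)
Conditions: catecholborane (3 equiv), RhCl(PPh3)3 (3 mol%), THF, 0 °C → rt; then 30% H2O2, pH 7 phosphate buffer, 0 °C
Reagents that add atoms: hydrogen peroxide, OO
Why: Rhodium-catalysed (Männig–Nöth) hydroboration is chemoselective for the terminal alkene over the ketone and lactone and anti-Markovnikov, and buffered oxidation gives the primary alcohol without base that could epimerise C6.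

Step 10
Reactants: 17 ethyl prop-1-en-1-yl ether (E/Z mixture)
Product: 19 2-bromo-1-ethoxyprop-1-ene (E/Z mixture), via dibromide 18 (not isolated)
Conditions: Br2, CH2Cl2, −78 °C; then Et3N, 0 → 40 °C
Reagents that add atoms: bromine, BrBr
Why: Bromine addition to the enol ether then amine-induced loss of HBr through the α-bromo ether (the standard route to β-bromo enol ethers) gives the vinyl bromide, whose alkene geometry is irrelevant later.

Step 11
Reactants: 16 cis-fused γ-lactone with 6-(3-hydroxypropyl) and 7-oxo groups; 19 2-bromo-1-ethoxyprop-1-ene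
Product: 21 cis-fused γ-lactone (1R,2S,5S,6S,10S)-7-(1-ethoxyprop-1-en-2-yl)-7,10-dihydroxy-6-(3-hydroxypropyl)-10-methylspiro[4.5]decane with C1–O acylated by the C2 CH2C(=O) arm (C7 epimers), via vinyllithium 20 (not isolated)
Conditions: 19 (5 equiv), t-BuLi (10 equiv), Et2O, −78 °C; then 16, THF, −78 °C; H2O quench kept at pH ≥ 8
Reagents that add atoms: none
Why: Duhamel/Wollenberg-type addition of a β-lithio enol ether (a masked α-methyl acrolein anion), which adds 1,2 to the ketone much faster than to the γ-lactone at −78 °C; the new C7 carbinol centre is destroyed in step 16 so its configuration does not matter.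

Step 12
Reactants: 22 5-bromo-2-methylpent-2-ene
Product: 23 6-methylhept-5-en-1-yne
Conditions: LiC≡CH·H2NCH2CH2NH2, DMSO, 15 °C → rt
Reagents that add atoms: lithium acetylide–ethylenediamine complex, [Li]C#C.NCCN
Why: SN2 alkylation of acetylide by a primary homoallylic bromide, with no stereocentre formed.

Step 13
Reactants: 23 6-methylhept-5-en-1-yne
Product: 25 2-bromo-6-methylhepta-1,5-diene, via alkenylborane 24 (not isolated)
Conditions: B-bromo-9-borabicyclo[3.3.1]nonane, CH2Cl2, 0 °C; then AcOH, 0 °C → rt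
Reagents that add atoms: B-bromo-9-borabicyclo[3.3.1]nonane, BrB1C2CCCC1CCC2
Why: Hara–Suzuki bromoboration adds B–Br syn and Markovnikov (bromine to the internal carbon) to the terminal alkyne only, and protodeboronation leaves the 2-bromo-1-alkene with the trisubstituted alkene untouched.

Step 14
Reactants: 25 2-bromo-6-methylhepta-1,5-diene; 26 (E)-3-(dimethylamino)prop-2-enal
Product: 29 (2E)-8-methyl-4-methylidenenona-2,7-dienal, via vinyllithium 27 (not isolated), via amino alcohol 28 (not isolated)
Conditions: t-BuLi (2 equiv), Et2O, −78 °C; then 26, −78 → 0 °C; then 1 M HCl, 0 °C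
Reagents that add atoms: water, O
Why: 1,2-Addition of the vinyllithium to the vinylogous formamide then acid-induced loss of water and hydrolysis of the conjugated iminium (vinylogous Bouveault formylation) gives the (E)-enal under thermodynamic control.

Step 15
Reactants: 21 cis-fused γ-lactone with the 7-(1-ethoxyprop-1-en-2-yl) carbinol; 29 (2E)-8-methyl-4-methylidenenona-2,7-dienal
Product: 32 (E)-α-[(2E)-8-methyl-4-methylidenenona-2,7-dien-1-ylidene] lactone with 6-(3-acetoxypropyl) group and the 7-(1-ethoxyprop-1-en-2-yl) carbinol, via aldol adduct 30 (not isolated), via bis-acetate 31 (not isolated)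
Conditions: LiN(i-Pr)2 (4.5 equiv), THF, −78 °C; 29 (1.5 equiv); H2O; crude: Ac2O, Et3N, DMAP (cat.), CH2Cl2, 0 °C; then DBU, rt
Reagents that add atoms: acetic anhydride, CC(=O)OC(C)=O
Why: Lactone aldol addition (1,2 to the enal) then E1cB elimination of the secondary acetate gives the conjugated (E)-alkylidene lactone (chain anti to the lactone carbonyl, the thermodynamic isomer), which is the geometry of the trisubstituted alkene of the target; the tertiary hydroxyls are not acetylated and the stereocentres are not touched.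

Step 16
Reactants: 32 (E)-α-alkylidene lactone acetate
Product: 34 (2E)-2-[(1R,2S,5S,6R,10S)-1,10-dihydroxy-2-[(2E,4E)-1-hydroxy-10-methyl-6-methylideneundeca-2,4,9-trien-2-yl]-6-(3-hydroxypropyl)-10-methylspiro[4.5]decan-7-ylidene]propanal (CNP0246965.4), via pentaol enol ether 33 (not isolated)
Conditions: i-Bu2AlH (10 equiv), CH2Cl2, −78 → 0 °C; aqueous potassium sodium tartrate; then pyridinium p-toluenesulfonate (0.2 equiv), THF/H2O 4:1, 0 °C
Reagents that add atoms: water, O
Why: i-Bu2AlH reduces the unsaturated lactone 1,2 to the allylic 1,4-diol and cleaves the acetate while the enol ether survives, and mild acid then ionises the tertiary β-hydroxy enol ether to an ethoxy-stabilised allyl cation that is hydrolysed to the enal (Wollenberg/Duhamel unmasking), the rotamer with the larger CH=OEt arm next to the ring CH2 (C8) and the methyl next to the substituted C6 giving the required alkene geometry.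

## Compound list

1 | cyclohexane-1,3-dione | O=C1CCCC(=O)C1 | starting material
2 | 3-methoxycyclohex-2-en-1-one | COC1=CC(=O)CCC1 | intermediate
3 | 3-methoxy-6-methylcyclohex-2-en-1-one (racemic) | COC1=CC(=O)C(C)CC1 | intermediate
4 | (6S)-6-hydroxy-3-methoxy-6-methylcyclohex-2-en-1-one | COC1=CC(=O)[C@@](C)(O)CC1 | intermediate
5 | 5-bromopent-1-ene | C=CCCCBr | starting material
6 | pent-4-en-1-ylmagnesium bromide | C=CCCC[Mg]Br | intermediate (not isolated)
7 | (6S)-3-methoxy-6-methyl-1-(pent-4-en-1-yl)cyclohex-2-ene-1,6-diol (C1 epimers, magnesium alkoxide in the flask) | COC1=CC(O)(CCCC=C)[C@@](C)(O)CC1 | intermediate (not isolated)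
8 | (4S)-4-hydroxy-4-methyl-3-(pent-4-en-1-yl)cyclohex-2-en-1-one | C=CCCCC1=CC(=O)CC[C@]1(C)O | intermediate
9 | (4S)-3-(4,5-dihydroxypentyl)-4-hydroxy-4-methylcyclohex-2-en-1-one | OCC(O)CCCC1=CC(=O)CC[C@]1(C)O | intermediate (not isolated)
10 | 4-[(6S)-6-hydroxy-6-methyl-3-oxocyclohex-1-en-1-yl]butanal | O=CCCCC1=CC(=O)CC[C@]1(C)O | intermediate
11 | methyl (3S)-3-formyl-5-[(6S)-6-hydroxy-6-methyl-3-oxocyclohex-1-en-1-yl]pentanoate | COC(=O)C[C@@H](C=O)CCC1=CC(=O)CC[C@]1(C)O | intermediate
12 | methyl 2-[(2S,5R,6S,10S)-10-hydroxy-10-methyl-1,7-dioxo-6-(prop-2-en-1-yl)spiro[4.5]decan-2-yl]acetate | COC(=O)C[C@@H]1CC[C@]2([C@H](CC=C)C(=O)CC[C@]2(C)O)C1=O | intermediate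
13 | methyl 2-[(1R,2S,5S,6S,10S)-1,10-dihydroxy-10-methyl-7-oxo-6-(prop-2-en-1-yl)spiro[4.5]decan-2-yl]acetate | COC(=O)C[C@@H]1CC[C@]2([C@H](CC=C)C(=O)CC[C@]2(C)O)[C@@H]1O | intermediate (not isolated)
14 | cis-fused γ-lactone of 13: (2'S,3aS,6S,6aR,6'S)-6'-hydroxy-6'-methyl-2'-(prop-2-en-1-yl)hexahydrospiro[cyclopenta[b]furan-6,1'-cyclohexane]-2,3'-dione | O=C1C[C@@H]2CC[C@]3([C@H](CC=C)C(=O)CC[C@]3(C)O)[C@@H]2O1 | intermediate
15 | catechol boronate of 16 (2'-[3-(1,3,2-benzodioxaborol-2-yl)propyl] analogue of 14) | O=C1C[C@@H]2CC[C@]3([C@H](CCCB4Oc5ccccc5O4)C(=O)CC[C@]3(C)O)[C@@H]2O1 | intermediate (not isolated)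
16 | (2'S,3aS,6S,6aR,6'S)-6'-hydroxy-2'-(3-hydroxypropyl)-6'-methylhexahydrospiro[cyclopenta[b]furan-6,1'-cyclohexane]-2,3'-dione | O=C1C[C@@H]2CC[C@]3([C@H](CCCO)C(=O)CC[C@]3(C)O)[C@@H]2O1 | intermediate
17 | ethyl prop-1-en-1-yl ether (E/Z mixture) | CCOC=CC | starting material
18 | 1,2-dibromo-1-ethoxypropane | CCOC(Br)C(C)Br | intermediate (not isolated)
19 | 2-bromo-1-ethoxyprop-1-ene (E/Z mixture) | CCOC=C(C)Br | intermediate
20 | (1-ethoxyprop-1-en-2-yl)lithium | CCOC=C(C)[Li] | intermediate (not isolated)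
21 | lactone 16 with the 3'-ketone converted into a tertiary carbinol bearing a 1-ethoxyprop-1-en-2-yl group (carbinol epimers, enol ether E/Z) | O=C1C[C@@H]2CC[C@]3([C@H](CCCO)C(O)(C(C)=COCC)CC[C@]3(C)O)[C@@H]2O1 | intermediate
22 | 5-bromo-2-methylpent-2-ene | CC(C)=CCCBr | starting material
23 | 6-methylhept-5-en-1-yne | C#CCCC=C(C)C | intermediate
24 | 9-[(1Z)-2-bromo-6-methylhepta-1,5-dien-1-yl]-9-borabicyclo[3.3.1]nonane | Br/C(CCC=C(C)C)=C\B1C2CCCC1CCC2 | intermediate (not isolated)
25 | 2-bromo-6-methylhepta-1,5-diene | C=C(Br)CCC=C(C)C | intermediate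
26 | (E)-3-(dimethylamino)prop-2-enal | CN(C)/C=C/C=O | starting material
27 | (6-methylhepta-1,5-dien-2-yl)lithium | C=C([Li])CCC=C(C)C | intermediate (not isolated)
28 | (1E)-1-(dimethylamino)-8-methyl-4-methylidenenona-1,7-dien-3-ol (lithium alkoxide in the flask) | CN(C)/C=C/C(O)C(=C)CCC=C(C)C | intermediate (not isolated)
29 | (2E)-8-methyl-4-methylidenenona-2,7-dienal | O=C/C=C/C(=C)CCC=C(C)C | intermediate
30 | aldol adduct of 21 and 29 (lactone α-carbon bears CH(OH)–CH=CH–C(=CH2)–CH2CH2CH=CMe2; diastereomer mixture) | O=C1C(C(O)/C=C/C(=C)CCC=C(C)C)[C@@H]2CC[C@]3([C@H](CCCO)C(O)(C(C)=COCC)CC[C@]3(C)O)[C@@H]2O1 | intermediate (not isolated)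
31 | bis-acetate of 30 (secondary aldol hydroxyl and primary hydroxyl acetylated) | O=C1C(C(OC(C)=O)/C=C/C(=C)CCC=C(C)C)[C@@H]2CC[C@]3([C@H](CCCOC(C)=O)C(O)(C(C)=COCC)CC[C@]3(C)O)[C@@H]2O1 | intermediate (not isolated)
32 | (E)-α-[(2E)-8-methyl-4-methylidenenona-2,7-dien-1-ylidene] lactone with 2'-(3-acetoxypropyl) group and the 3'-(1-ethoxyprop-1-en-2-yl) carbinol | O=C1/C(=C/C=C/C(=C)CCC=C(C)C)[C@@H]2CC[C@]3([C@H](CCCOC(C)=O)C(O)(C(C)=COCC)CC[C@]3(C)O)[C@@H]2O1 | intermediate
33 | (1R,2S,5S,6S,10S)-7-(1-ethoxyprop-1-en-2-yl)-2-[(2E,4E)-1-hydroxy-10-methyl-6-methylideneundeca-2,4,9-trien-2-yl]-6-(3-hydroxypropyl)-10-methylspiro[4.5]decane-1,7,10-triol (C7 epimers) | C=C(/C=C/C=C(/CO)[C@@H]1CC[C@]2([C@H](CCCO)C(O)(C(C)=COCC)CC[C@]2(C)O)[C@@H]1O)CCC=C(C)C | intermediate (not isolated)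
34 | (2E)-2-[(1R,2S,5S,6R,10S)-1,10-dihydroxy-2-[(2E,4E)-1-hydroxy-10-methyl-6-methylideneundeca-2,4,9-trien-2-yl]-6-(3-hydroxypropyl)-10-methylspiro[4.5]decan-7-ylidene]propanal | C=C(/C=C/C=C(/CO)[C@@H]1CC[C@]2([C@H](CCCO)/C(=C(\C)C=O)CC[C@]2(C)O)[C@@H]1O)CCC=C(C)C | target

## Step count

Total: 16 steps. Longest linear sequence: 12 steps (steps 1–9, 11, 15, 16). Side branches: steps 12–14 (dienal 29) and step 10 (bromide 19).

## Three steps most likely to fail, with fallbacks

Step 7 (radical cascade). The α-keto radical may simply be reduced (plain hydroacylation without allyl transfer), or hydrogen abstraction may be unselective. The fallback sets out from 11 and returns at 12. Pinnick oxidation (NaClO2, NaH2PO4, 2-methylbut-2-ene) gives (2S)-4-[(6S)-6-hydroxy-6-methyl-3-oxocyclohex-1-en-1-yl]-2-(2-methoxy-2-oxoethyl)butanoic acid F1. PhSeSePh/PBu3 converts it into the Se-phenyl selenoester F2. A tin-mediated chain (allylSnBu3 3 equiv, AIBN, benzene, 80 °C) then generates the same acyl radical by abstraction of the phenylselanyl group; 5-exo closure and allyl transfer from the stannane deliver 12.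

Step 6 (α-alkylation with a simple bromoacetate, and the level of stereocontrol at C2). The fallback sets out from 10 and returns at 14. Bromoacetonitrile, the best-documented electrophile for this organocatalytic alkylation, is used with Ru(bpy)3Cl2 and the same imidazolidinone to give (3S)-3-formyl-5-[(6S)-6-hydroxy-6-methyl-3-oxocyclohex-1-en-1-yl]pentanenitrile F3. The cascade of step 7 gives the cyanomethyl spiro diketone F4. Me4NBH(OAc)3 gives the cis-hydroxy nitrile F5. An intramolecular Pinner lactonisation (HCl, Et2O/H2O, 0 °C → rt) closes the lactone and gives 14.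

Step 16 (unmasking of the enal: premature rearrangement of the acid-labile carbinol in earlier steps, or poor alkene geometry). The fallback sets out from 16 and returns at 34.
- CH2=C(CH3)MgBr/CeCl3 adds to the ketone to give the isopropenyl carbinol F6.
- Aldol condensation with 29 as in step 15 gives the alkylidene lactone acetate F7.
- i-Bu2AlH gives the pentaol F8.
- t-BuMe2SiOTf/2,6-lutidine at −78 °C silylates the three non-tertiary hydroxyls to give the tris-silyl ether F9.
- Babler–Dauben oxidative transposition with [C5H5NH][CrO3Cl] gives the protected enal F10. The chromate ester shifts through a chair [3,3] transition state with the larger ring branch pseudo-equatorial, which places the methyl cis to C6.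
- HF·pyridine removes the silyl groups and gives 34.

## Further compounds

F1 | step 7 | (2S)-4-[(6S)-6-hydroxy-6-methyl-3-oxocyclohex-1-en-1-yl]-2-(2-methoxy-2-oxoethyl)butanoic acid | COC(=O)C[C@@H](C(=O)O)CCC1=CC(=O)CC[C@]1(C)O
F2 | step 7 | Se-phenyl (2S)-4-[(6S)-6-hydroxy-6-methyl-3-oxocyclohex-1-en-1-yl]-2-(2-methoxy-2-oxoethyl)butaneselenoate | COC(=O)C[C@@H](C(=O)[Se]c1ccccc1)CCC1=CC(=O)CC[C@]1(C)O
F3 | step 6 | (3S)-3-formyl-5-[(6S)-6-hydroxy-6-methyl-3-oxocyclohex-1-en-1-yl]pentanenitrile | N#CC[C@@H](C=O)CCC1=CC(=O)CC[C@]1(C)O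
F4 | step 6 | 2-[(2S,5R,6S,10S)-10-hydroxy-10-methyl-1,7-dioxo-6-(prop-2-en-1-yl)spiro[4.5]decan-2-yl]acetonitrile | N#CC[C@@H]1CC[C@]2([C@H](CC=C)C(=O)CC[C@]2(C)O)C1=O
F5 | step 6 | 2-[(1R,2S,5S,6S,10S)-1,10-dihydroxy-10-methyl-7-oxo-6-(prop-2-en-1-yl)spiro[4.5]decan-2-yl]acetonitrile | N#CC[C@@H]1CC[C@]2([C@H](CC=C)C(=O)CC[C@]2(C)O)[C@@H]1O
F6 | step 16 | lactone 16 with the 3'-ketone converted into a tertiary carbinol bearing a prop-1-en-2-yl group (carbinol epimers) | O=C1C[C@@H]2CC[C@]3([C@H](CCCO)C(O)(C(C)=C)CC[C@]3(C)O)[C@@H]2O1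
F7 | step 16 | (E)-α-[(2E)-8-methyl-4-methylidenenona-2,7-dien-1-ylidene] lactone with 2'-(3-acetoxypropyl) group and the 3'-(prop-1-en-2-yl) carbinol | O=C1/C(=C/C=C/C(=C)CCC=C(C)C)[C@@H]2CC[C@]3([C@H](CCCOC(C)=O)C(O)(C(C)=C)CC[C@]3(C)O)[C@@H]2O1
F8 | step 16 | (1R,2S,5S,6S,10S)-2-[(2E,4E)-1-hydroxy-10-methyl-6-methylideneundeca-2,4,9-trien-2-yl]-6-(3-hydroxypropyl)-10-methyl-7-(prop-1-en-2-yl)spiro[4.5]decane-1,7,10-triol | C=C(/C=C/C=C(/CO)[C@@H]1CC[C@]2([C@H](CCCO)C(O)(C(C)=C)CC[C@]2(C)O)[C@@H]1O)CCC=C(C)C
F9 | step 16 | tris(tert-butyldimethylsilyl) ether of F8 (C1–O, side-chain CH2–O and propyl CH2–O silylated; tertiary hydroxyls free) | C=C(/C=C/C=C(/CO[Si](C)(C)C(C)(C)C)[C@@H]1CC[C@]2([C@H](CCCO[Si](C)(C)C(C)(C)C)C(O)(C(C)=C)CC[C@]2(C)O)[C@@H]1O[Si](C)(C)C(C)(C)C)CCC=C(C)C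
F10 | step 16 | tris(tert-butyldimethylsilyl) ether of 34 (C1–O, side-chain CH2–O and propyl CH2–O silylated) | C=C(/C=C/C=C(/CO[Si](C)(C)C(C)(C)C)[C@@H]1CC[C@]2([C@H](CCCO[Si](C)(C)C(C)(C)C)/C(=C(\C)C=O)CC[C@]2(C)O)[C@@H]1O[Si](C)(C)C(C)(C)C)CCC=C(C)C
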